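**Retrosynthetic overview**
- Target 34 is reached from bicyclic enone 20 by late functional-group work: the C9 ester by SN2 of a carboxylate on a 9β-mesylate next to the C8 ketone, the O3 angelate on the equatorial 3α-alcohol, the C8 oxygen by enolate hydroxylation of the C9 ketone, and 10α-H by conjugate reduction.
- Feature used: in ring A the oxygenated C3 lies between C2 and the methyl-bearing C4 and quaternary C5, so C2=C3(OEt)–C4=C5 is a 2-alkoxydiene; C9 beside C10 is a carbonyl that activates a C1≡C10 alkyne on the C6–C7–C8–C9 tether that carries C7.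
- Key disconnection: C1–C2 and C5–C10 by an intramolecular Diels–Alder reaction of ynone 19; rings A and B are formed together in this one step.
- 19 comes from (S)-carvone 1: periodate cleavage gives the C5–C9 chain with C7 intact; the (E)-C4=C5 alkene is fixed by a (Z)-enol triflate and Negishi methylation; the diene is made by Tebbe methylenation (ethoxy in place of silyloxy, so that fluoride and oxidants can follow); the ynone by ethynylation and oxidation.

Key step: step 14

Remark: atoms carry eremophilane numbers (C14 on C5, C15 on C4, isopropenyl C11–C13 on C7; β is the face of C14); centres that become trigonal later (C4 in 11, the carbinol carbon of 18, C8 in 23 to 31) are of no consequence, and 23 to 31 are drawn as the 8α epimers expected from axial attack on the enolate.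

**Step 1**
Reactants: 1 (S)-carvone
Product: 2 (1S,4S,6S)-1-methyl-4-(prop-1-en-2-yl)-7-oxabicyclo[4.1.0]heptan-2-one
Conditions: H2O2 (35% aqueous), NaOH (0.3 equiv), MeOH, 0 °C
Reagents that add atoms: hydrogen peroxide, OO
Why: Weitz–Scheffer epoxidation: the hydroperoxide anion adds only to the electron-poor enone alkene, anti to the isopropenyl group, and leaves the isopropenyl alkene untouched; the two new centres are destroyed in step 2.

**Step 2**
Reactants: 2 carvone epoxide
Product: 5 (S)-5-oxo-3-(prop-1-en-2-yl)pentanoic acid, via ketodiol 3 (not isolated), via dione aldehyde 4 (not isolated)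
Conditions: 0.5 M H2SO4, THF/H2O, rt; then NaIO4 (2.5 equiv), 0 °C → rt
Reagents that add atoms: water, O; sodium periodate, [Na+].[O-]I(=O)(=O)=O
Why: Acid-catalysed epoxide hydrolysis followed by Malaprade periodate cleavage, first of the glycol and then of the resulting 1,2-dione, excises the methyl-bearing ring carbon as acetic acid and leaves the future C5 as the acid and the future C9 as the aldehyde on either side of the untouched C7 centre.

**Step 3**
Reactants: 5 acid aldehyde
Product: 7 (S)-4-(prop-1-en-2-yl)oxan-2-one, via hydroxy acid 6 (not isolated)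
Conditions: NaBH4, NaHCO3, EtOH/H2O, 0 °C; then NaHSO4 (aqueous) to pH 3, PPTS (cat), PhMe, 40 °C
Reagents that add atoms: none
Why: Borohydride reduces the aldehyde but not the carboxylate, and the δ-hydroxy acid lactonises on mild acidification, so the two chain ends stay differentiated as the C5 acyl group and the C9 oxygen.

**Step 4**
Reactants: 7 lactone
Product: 8 (S)-5-hydroxy-N-methoxy-N-methyl-3-(prop-1-en-2-yl)pentanamide
Conditions: MeNH(OMe)·HCl, AlMe3, CH2Cl2, 0 °C → rt
Reagents that add atoms: N,O-dimethylhydroxylamine hydrochloride, CNOC.Cl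
Why: Weinreb aminolysis of the lactone by the aluminium amide gives the C5 Weinreb amide and frees the C9 hydroxyl, which is silylated at once in step 5 to prevent relactonisation.

**Step 5**
Reactants: 8 hydroxy Weinreb amide
Product: 9 (S)-5-(tert-butyldimethylsilyloxy)-N-methoxy-N-methyl-3-(prop-1-en-2-yl)pentanamide
Conditions: TBSCl, imidazole, DMF, rt
Reagents that add atoms: tert-butyldimethylsilyl chloride, CC(C)(C)[Si](C)(C)Cl
Why: Standard imidazole-catalysed silylation of the primary alcohol protects C9–O through the enolate, palladium and titanium steps.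

**Step 6**
Reactants: 9 silyl Weinreb amide; 10 ethyl propanoate
Product: 11 ethyl (5S)-7-(tert-butyldimethylsilyloxy)-2-methyl-3-oxo-5-(prop-1-en-2-yl)heptanoate (C2 epimers)
Conditions: 10, LiN(iPr)2, THF, −78 °C; then 9, −78 → −20 °C
Reagents that add atoms: ethyl propanoate (10), CCC(=O)OCC
Why: Crossed Claisen-type acylation of the lithium enolate of 10 by the Weinreb amide gives the α-methyl β-keto ester without over-addition, adding C4, C15 and C3; the new C4 centre is a mixture that disappears in step 7.

**Step 7**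
Reactants: 11 β-keto ester
Product: 13 ethyl (2Z,5S)-7-(tert-butyldimethylsilyloxy)-2-methyl-5-(prop-1-en-2-yl)-3-(trifluoromethylsulfonyloxy)hept-2-enoate, via sodium enolate 12 (not isolated)
Conditions: NaH, THF, 0 °C; then PhNTf2, 0 °C → rt
Reagents that add atoms: N-phenylbis(trifluoromethanesulfonimide), O=S(=O)(N(c1ccccc1)S(=O)(=O)C(F)(F)F)C(F)(F)F
Why: The sodium enolate of a β-keto ester is chelated and therefore Z, so O-triflation gives the (Z)-enol triflate in which the triflate is cis to the ester and the tether carbon C6 is trans to it.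

**Step 8**
Reactants: 13 (Z)-enol triflate
Product: 14 ethyl (2E,5R)-7-(tert-butyldimethylsilyloxy)-2,3-dimethyl-5-(prop-1-en-2-yl)hept-2-enoate
Conditions: MeZnCl, Pd(PPh3)4 (5 mol %), THF, rt → 50 °C
Reagents that add atoms: methylzinc chloride, C[Zn]Cl
Why: Negishi coupling of the enol triflate proceeds with retention at the alkene, so the new methyl C14 is cis to the ester and C6 trans, which is the (E)-tetrasubstituted C4=C5 alkene needed to keep the tether on the outside of the diene.

**Step 9**
Reactants: 14 (E)-enoate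
Product: 15 tert-butyl{[(3R,5E)-7-ethoxy-5,6-dimethyl-3-(prop-1-en-2-yl)octa-5,7-dien-1-yl]oxy}dimethylsilane
Conditions: Cp2Ti(μ-CH2)(μ-Cl)AlMe2, pyridine (cat), THF/PhMe, −40 °C → rt; aqueous NaOH quench
Reagents that add atoms: Cp2Ti(μ-CH2)(μ-Cl)AlMe2, C[Al-]1(C)C[Ti](C2C=CC=C2)(C2C=CC=C2)[Cl+]1
Why: Tebbe methylenation converts the ester carbonyl into a vinyl ether through the titanium methylidene and an oxatitanacyclobutane, and so gives the 2-ethoxy-1,3-diene C2=C3(OEt)–C4=C5 in one step, without protic acid or base that could scramble the tetrasubstituted alkene.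

**Step 10**
Reactants: 15 silyl ether
Product: 16 (3R,5E)-7-ethoxy-5,6-dimethyl-3-(prop-1-en-2-yl)octa-5,7-dien-1-ol
Conditions: Bu4NF, THF, 0 °C → rt
Reagents that add atoms: none
Why: Fluoride cleaves the primary silyl ether while the alkyl enol ether of the diene is inert to fluoride, which is the reason for using an ethoxy and not a silyloxy diene.

**Step 11**
Reactants: 16 dienyl alcohol
Product: 17 (3R,5E)-7-ethoxy-5,6-dimethyl-3-(prop-1-en-2-yl)octa-5,7-dienal
Conditions: DMP, NaHCO3, CH2Cl2, 0 °C
Reagents that add atoms: none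
Why: Bicarbonate-buffered Dess–Martin oxidation gives the aldehyde under non-acidic conditions that the ethoxydiene tolerates.

**Step 12**
Reactants: 17 aldehyde
Product: 18 (5R,7E)-9-ethoxy-7,8-dimethyl-5-(prop-1-en-2-yl)deca-7,9-dien-1-yn-3-ol (C3 epimers)
Conditions: HC≡CMgBr, THF, −78 → 0 °C
Reagents that add atoms: ethynylmagnesium bromide, C#C[Mg]Br
Why: Grignard addition of the acetylide to the aldehyde brings in C10 and C1; the carbinol configuration is irrelevant because it is oxidised in step 13.

**Step 13**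
Reactants: 18 propargylic alcohol
Product: 19 (5R,7E)-9-ethoxy-7,8-dimethyl-5-(prop-1-en-2-yl)deca-7,9-dien-1-yn-3-one
Conditions: DMP, NaHCO3, CH2Cl2, 0 °C; filtration through neutral alumina
Reagents that add atoms: none
Why: Dess–Martin oxidation of the propargylic alcohol releases the electron-poor ynone only now, buffered so that the enol ether survives, and the crude ynone is taken straight into the cycloaddition.

**Step 14**
Reactants: 19 ethoxydiene ynone
Product: 20 (3R,4aR)-6-ethoxy-4a,5-dimethyl-3-(prop-1-en-2-yl)-3,4,4a,7-tetrahydronaphthalen-1(2H)-one (3-ethoxyeremophila-1(10),3,11-trien-9-one)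
Conditions: PhMe (0.005 M), BHT (cat), 100 °C, sealed tube
Reagents that add atoms: none
Why: Thermal intramolecular Diels–Alder reaction: a concerted but asynchronous [4+2] cycloaddition in which the nucleophilic enol ether terminus C2 bonds to the electrophilic ynone β-carbon C1 ahead of the more hindered C5–C10 bond, the closest known reaction type being the intramolecular cycloaddition of 2-silyloxy- and 2-alkoxydienes with tethered ynones released by oxidation of the propargylic alcohol. Ring A (a six-membered cyclohexa-1,4-diene) is closed by the cycloaddition itself through C1–C2 and C5–C10, and ring B (six-membered) is closed by the same C5–C10 bond through the four-atom tether C6–C7–C8–C9 in the fused mode, the short tether excluding the bridged regiochemistry. C5 is the only new stereocentre, since the alkyne removes any endo/exo question and leaves C10 trigonal, and it is controlled by C7: closure of ring A requires C4 to stay anti to C9 about the forming C5–C10 bond, so C14 is necessarily axial on the chair-like ring B tether, and the isopropenyl group on C7 takes the equatorial position, trans to C14, whereas the other diastereomer would need a 1,3-diaxial C14/isopropenyl contact or a boat tether. The step needs reactivity at the fully substituted C5 terminus and attack on the correct diene face; the (E) geometry fixed in steps 7 and 8 keeps the tether on the outside of the s-cis diene, and the matched polarity of the 2-ethoxydiene and the ynone provides the driving force.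

**Step 15**
Reactants: 20 bicyclic enone
Product: 21 trans-fused ketone 3-ethoxy-10αH-eremophila-3,11-dien-9-one
Conditions: [(Ph3P)CuH]6, H2O (3 equiv), PhMe/THF, rt; then DBU (0.2 equiv), rt
Reagents that add atoms: none
Why: Conjugate reduction by the copper hydride delivers hydride to C1 and C10 is protonated from the α-face, anti to the C14 methyl on the neighbouring carbon; C10 remains enolisable, and DBU equilibration converges on the more stable trans-fused ketone with the isopropenyl group equatorial, as known for 5α-6-oxo steroids.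

**Step 16**
Reactants: 21 trans-fused ketone
Product: 23 3-ethoxy-8α-hydroxy-10αH-eremophila-3,11-dien-9-one, via sodium enolate 22 (not isolated)
Conditions: NaN(SiMe3)2, THF, −78 °C; then 2-(benzenesulfonyl)-3-phenyloxaziridine, −78 °C
Reagents that add atoms: 2-(benzenesulfonyl)-3-phenyloxaziridine, O=S(=O)(c1ccccc1)N1OC1c1ccccc1
Why: Kinetic deprotonation takes place at the C8 methylene and not at the C10 methine, and enolate hydroxylation with the N-sulfonyloxaziridine (Davis oxidation) at −78 °C leaves the enol ether and the isopropenyl alkene untouched.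

**Step 17**
Reactants: 23 α-hydroxy ketone
Product: 24 8α-(tert-butyldimethylsilyloxy)-3-ethoxy-10αH-eremophila-3,11-dien-9-one
Conditions: TBSOTf, 2,6-lutidine, CH2Cl2, −78 → 0 °C
Reagents that add atoms: tert-butyldimethylsilyl triflate, CC(C)(C)[Si](C)(C)OS(=O)(=O)C(F)(F)F
Why: Silylation with the silyl triflate and 2,6-lutidine protects O8 so that O9 can be handled separately after reduction.

**Step 18**
Reactants: 24 silyloxy ketone
Product: 25 8α-(tert-butyldimethylsilyloxy)-3-ethoxy-10αH-eremophila-3,11-dien-9β-ol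
Conditions: NaBH4, MeOH/CH2Cl2, −40 → 0 °C
Reagents that add atoms: none
Why: Borohydride attacks C9 from the α-face because the β-face is shielded by the syn-axial C14 methyl, the same course that turns 6-oxo steroids into 6β-alcohols, and gives the axial 9β-alcohol.

**Step 19**
Reactants: 25 enol ether alcohol
Product: 26 8α-(tert-butyldimethylsilyloxy)-9β-hydroxy-4αH,10αH-eremophil-11-en-3-one
Conditions: oxalic acid (5% aqueous), THF, rt
Reagents that add atoms: water, O
Why: Mild acid hydrolysis of the enol ether unmasks the C3 ketone; C4 is protonated axially from the α-face, anti to C14, which gives the equatorial 4β-methyl group, also the thermodynamic epimer of this enolisable centre.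

**Step 20**
Reactants: 26 C3 ketone
Product: 27 8α-(tert-butyldimethylsilyloxy)-4αH,10αH-eremophil-11-ene-3α,9β-diol
Conditions: Li, NH3 (liquid), THF, t-BuOH, −78 °C
Reagents that add atoms: none
Why: Dissolving-metal reduction is under thermodynamic control and gives the equatorial 3α-alcohol, which hydride reagents would not deliver because their axial approach is blocked by C14; the silyl ether, the free alcohol and the isopropenyl group are inert.

**Step 21**
Reactants: 27 diol; 28 angelic acid
Product: 29 3α-angeloyloxy-8α-(tert-butyldimethylsilyloxy)-4αH,10αH-eremophil-11-en-9β-ol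
Conditions: 28, 2,4,6-trichlorobenzoyl chloride, Et3N, PhMe, rt; then 27, 75 °C
Reagents that add atoms: angelic acid (28), C/C=C(/C)C(=O)O
Why: Yamaguchi esterification through the mixed anhydride acylates the accessible equatorial 3α-hydroxyl and not the axial 9β-hydroxyl, which is 1,3-diaxial to C14, under conditions known to keep the Z geometry of angelates.

**Step 22**
Reactants: 29 angelate alcohol
Product: 30 3α-angeloyloxy-8α-(tert-butyldimethylsilyloxy)-9β-methanesulfonyloxy-4αH,10αH-eremophil-11-ene
Conditions: MsCl, Et3N, CH2Cl2, −10 → 0 °C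
Reagents that add atoms: methanesulfonyl chloride, CS(=O)(=O)Cl
Why: Mesylation through sulfene is little affected by steric hindrance and turns the 9β-hydroxyl into a leaving group with retention.

**Step 23**
Reactants: 30 mesylate
Product: 31 3α-angeloyloxy-9β-methanesulfonyloxy-4αH,10αH-eremophil-11-en-8α-ol
Conditions: HF·pyridine, pyridine, THF, 0 °C → rt
Reagents that add atoms: none
Why: Acidic fluoride removes the silyl ether without base, so the β-hydroxy mesylate does not close to an epoxide and the angelate is not isomerised.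

**Step 24**
Reactants: 31 hydroxy mesylate
Product: 32 3α-angeloyloxy-9β-methanesulfonyloxy-4αH,10αH-eremophil-11-en-8-one
Conditions: DMP, NaHCO3, CH2Cl2, 0 °C → rt
Reagents that add atoms: none
Why: Dess–Martin oxidation gives the C8 ketone, which activates the neighbouring axial mesylate for substitution.

**Step 25**
Reactants: 32 α-mesyloxy ketone; 33 (E)-3-methylpent-2-enoic acid
Product: 34 CNP0301161.1 (3α-angeloyloxy-9α-[(E)-3-methylpent-2-enoyloxy]-4αH,10αH-eremophil-11-en-8-one)
Conditions: 33, Cs2CO3, DMF, rt → 40 °C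
Reagents that add atoms: (E)-3-methylpent-2-enoic acid (33), CC/C(C)=C/C(=O)O
Why: SN2 displacement of the axial α-keto mesylate by the cesium carboxylate inverts C9 to the equatorial 9α-ester, which is also the thermodynamically preferred epimer of this enolisable centre, and the weakly basic carboxylate leaves the angelate and the β,γ-unsaturated ketone unchanged.

**Compound list**
1 | (S)-carvone | CC1=CC[C@@H](CC1=O)C(C)=C | starting material
2 | (1S,4S,6S)-1-methyl-4-(prop-1-en-2-yl)-7-oxabicyclo[4.1.0]heptan-2-one | C[C@]12O[C@H]1C[C@@H](CC2=O)C(C)=C | intermediate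
3 | (2S,3R,5S)-2,3-dihydroxy-2-methyl-5-(prop-1-en-2-yl)cyclohexan-1-one | C[C@]1(O)[C@H](O)C[C@@H](CC1=O)C(C)=C | intermediate (not isolated)
4 | (S)-5,6-dioxo-3-(prop-1-en-2-yl)heptanal | O=CC[C@@H](CC(=O)C(C)=O)C(C)=C | intermediate (not isolated)
5 | (S)-5-oxo-3-(prop-1-en-2-yl)pentanoic acid | O=CC[C@@H](CC(=O)O)C(C)=C | intermediate
6 | (S)-5-hydroxy-3-(prop-1-en-2-yl)pentanoic acid | OCC[C@@H](CC(=O)O)C(C)=C | intermediate (not isolated)
7 | (S)-4-(prop-1-en-2-yl)oxan-2-one | O=C1C[C@H](CCO1)C(C)=C | intermediate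
8 | (S)-5-hydroxy-N-methoxy-N-methyl-3-(prop-1-en-2-yl)pentanamide | CON(C)C(=O)C[C@H](CCO)C(C)=C | intermediate
9 | (S)-5-(tert-butyldimethylsilyloxy)-N-methoxy-N-methyl-3-(prop-1-en-2-yl)pentanamide | CON(C)C(=O)C[C@H](CCO[Si](C)(C)C(C)(C)C)C(C)=C | intermediate
10 | ethyl propanoate | CCC(=O)OCC | starting material
11 | ethyl (5S)-7-(tert-butyldimethylsilyloxy)-2-methyl-3-oxo-5-(prop-1-en-2-yl)heptanoate (C2 epimers, centre left open) | CCOC(=O)C(C)C(=O)C[C@H](CCO[Si](C)(C)C(C)(C)C)C(C)=C | intermediate
12 | sodium (Z)-enolate of 11 | [Na+].CCOC(=O)/C(C)=C(\[O-])C[C@H](CCO[Si](C)(C)C(C)(C)C)C(C)=C | intermediate (not isolated)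
13 | ethyl (2Z,5S)-7-(tert-butyldimethylsilyloxy)-2-methyl-5-(prop-1-en-2-yl)-3-(trifluoromethylsulfonyloxy)hept-2-enoate | CCOC(=O)/C(C)=C(\OS(=O)(=O)C(F)(F)F)C[C@H](CCO[Si](C)(C)C(C)(C)C)C(C)=C | intermediate
14 | ethyl (2E,5R)-7-(tert-butyldimethylsilyloxy)-2,3-dimethyl-5-(prop-1-en-2-yl)hept-2-enoate | CCOC(=O)/C(C)=C(\C)C[C@H](CCO[Si](C)(C)C(C)(C)C)C(C)=C | intermediate
15 | tert-butyl{[(3R,5E)-7-ethoxy-5,6-dimethyl-3-(prop-1-en-2-yl)octa-5,7-dien-1-yl]oxy}dimethylsilane | CCOC(=C)/C(C)=C(\C)C[C@H](CCO[Si](C)(C)C(C)(C)C)C(C)=C | intermediate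
16 | (3R,5E)-7-ethoxy-5,6-dimethyl-3-(prop-1-en-2-yl)octa-5,7-dien-1-ol | CCOC(=C)/C(C)=C(\C)C[C@H](CCO)C(C)=C | intermediate
17 | (3R,5E)-7-ethoxy-5,6-dimethyl-3-(prop-1-en-2-yl)octa-5,7-dienal | CCOC(=C)/C(C)=C(\C)C[C@H](CC=O)C(C)=C | intermediate
18 | (5R,7E)-9-ethoxy-7,8-dimethyl-5-(prop-1-en-2-yl)deca-7,9-dien-1-yn-3-ol (C3 epimers, centre left open) | CCOC(=C)/C(C)=C(\C)C[C@H](CC(O)C#C)C(C)=C | intermediate
19 | (5R,7E)-9-ethoxy-7,8-dimethyl-5-(prop-1-en-2-yl)deca-7,9-dien-1-yn-3-one | CCOC(=C)/C(C)=C(\C)C[C@H](CC(=O)C#C)C(C)=C | intermediate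
20 | (3R,4aR)-6-ethoxy-4a,5-dimethyl-3-(prop-1-en-2-yl)-3,4,4a,7-tetrahydronaphthalen-1(2H)-one | C=C(C)[C@@H]1C[C@]2(C)C(C)=C(OCC)CC=C2C(=O)C1 | intermediate
21 | 3-ethoxy-10αH-eremophila-3,11-dien-9-one (trans-fused; 5β-methyl, 7α-isopropenyl) | C=C(C)[C@@H]1C[C@]2(C)C(C)=C(OCC)CC[C@H]2C(=O)C1 | intermediate
22 | sodium 8(9)-enolate of 21 | [Na+].C=C(C)[C@@H]1C[C@]2(C)C(C)=C(OCC)CC[C@H]2C([O-])=C1 | intermediate (not isolated)
23 | 3-ethoxy-8α-hydroxy-10αH-eremophila-3,11-dien-9-one | C=C(C)[C@@H]1C[C@]2(C)C(C)=C(OCC)CC[C@H]2C(=O)[C@@H]1O | intermediate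
24 | 8α-(tert-butyldimethylsilyloxy)-3-ethoxy-10αH-eremophila-3,11-dien-9-one | C=C(C)[C@@H]1C[C@]2(C)C(C)=C(OCC)CC[C@H]2C(=O)[C@@H]1O[Si](C)(C)C(C)(C)C | intermediate
25 | 8α-(tert-butyldimethylsilyloxy)-3-ethoxy-10αH-eremophila-3,11-dien-9β-ol | C=C(C)[C@@H]1C[C@]2(C)C(C)=C(OCC)CC[C@H]2[C@@H](O)[C@@H]1O[Si](C)(C)C(C)(C)C | intermediate
26 | 8α-(tert-butyldimethylsilyloxy)-9β-hydroxy-4αH,10αH-eremophil-11-en-3-one | C=C(C)[C@@H]1C[C@]2(C)[C@@H](C)C(=O)CC[C@H]2[C@@H](O)[C@@H]1O[Si](C)(C)C(C)(C)C | intermediate
27 | 8α-(tert-butyldimethylsilyloxy)-4αH,10αH-eremophil-11-ene-3α,9β-diol | C=C(C)[C@@H]1C[C@]2(C)[C@@H](C)[C@H](O)CC[C@H]2[C@@H](O)[C@@H]1O[Si](C)(C)C(C)(C)C | intermediate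
28 | angelic acid, (Z)-2-methylbut-2-enoic acid | C/C=C(/C)C(=O)O | starting material
29 | 3α-angeloyloxy-8α-(tert-butyldimethylsilyloxy)-4αH,10αH-eremophil-11-en-9β-ol | C=C(C)[C@@H]1C[C@]2(C)[C@@H](C)[C@H](OC(=O)/C(C)=C\C)CC[C@H]2[C@@H](O)[C@@H]1O[Si](C)(C)C(C)(C)C | intermediate
30 | 3α-angeloyloxy-8α-(tert-butyldimethylsilyloxy)-9β-methanesulfonyloxy-4αH,10αH-eremophil-11-ene | C=C(C)[C@@H]1C[C@]2(C)[C@@H](C)[C@H](OC(=O)/C(C)=C\C)CC[C@H]2[C@@H](OS(C)(=O)=O)[C@@H]1O[Si](C)(C)C(C)(C)C | intermediate
31 | 3α-angeloyloxy-9β-methanesulfonyloxy-4αH,10αH-eremophil-11-en-8α-ol | C=C(C)[C@@H]1C[C@]2(C)[C@@H](C)[C@H](OC(=O)/C(C)=C\C)CC[C@H]2[C@@H](OS(C)(=O)=O)[C@@H]1O | intermediate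
32 | 3α-angeloyloxy-9β-methanesulfonyloxy-4αH,10αH-eremophil-11-en-8-one | C=C(C)[C@@H]1C[C@]2(C)[C@@H](C)[C@H](OC(=O)/C(C)=C\C)CC[C@H]2[C@@H](OS(C)(=O)=O)C1=O | intermediate
33 | (E)-3-methylpent-2-enoic acid | CC/C(C)=C/C(=O)O | starting material
34 | CNP0301161.1, 3α-angeloyloxy-9α-[(E)-3-methylpent-2-enoyloxy]-4αH,10αH-eremophil-11-en-8-one | C=C(C)[C@@H]1C[C@]2(C)[C@@H](C)[C@H](OC(=O)/C(C)=C\C)CC[C@H]2[C@H](OC(=O)/C=C(\C)CC)C1=O | target

**Totals**
Total step count: 25. Longest linear sequence: 25 steps (1 to 34); 10, 28 and 33 are bought.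

**Steps most likely to fail, and fallbacks**

First, step 14. The cycloaddition may be too slow because the fully substituted C5 terminus disfavours the s-cis diene conformer, so that oligomerisation of the terminal ynone or loss of the enol ether takes over. The fallback sets out from aldehyde 17 and uses an alkene dienophile, which can be activated by Me2AlCl at low temperature. Addition of CH2=CHMgBr to 17 gives the allylic alcohol F1, and buffered Dess–Martin oxidation gives the trienone F2. Its intramolecular Diels–Alder reaction (PhMe, heat, or Me2AlCl, CH2Cl2, −78 °C) forms the same C1–C2 and C5–C10 bonds and gives the C1-saturated ketone directly. Any cis-fused epimer F3 is equilibrated with DBU, and the sequence rejoins the route at 21, with steps 12 to 15 left out.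

Second, step 25. Substitution at C9 may lose to E2 removal of the axial 10α-hydrogen, which would give the conjugated 9(10)-en-8-one. Inversion would also be wrong if step 18 had given the other carbinol epimer. The fallback sets out from 29 and relies on thermodynamic control in place of inversion. The hindered 9β-hydroxyl is acylated under forcing conditions (LiN(SiMe3)2, then the acid chloride made from 33) to give the diester F4. HF·pyridine then gives the alcohol F5, and Dess–Martin oxidation gives the 9β-acyloxy ketone F6. Mild equilibration (KOAc, AcOH, or Et3N) moves the acyloxy group from the axial position, 1,3-diaxial to C14, to the equatorial one, as known for 2β-acyloxy-3-oxo steroids, and the sequence comes back at 34.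

Third, step 20. The dissolving-metal reduction may show incomplete thermodynamic control, pinacol coupling, or silyl migration from O8 to O9 in the lithium alkoxide. The fallback sets out from 26 and uses kinetic reduction followed by invertive esterification. LiBH(s-Bu)3 (THF, −78 °C) attacks C3 from the open α-face and gives the axial 3β-alcohol F7. Mitsunobu esterification of F7 with angelic acid 28 (PPh3, DIAD, PhMe, 0 °C → rt) takes place at the less hindered C3 carbinol with inversion, and the sequence comes back at 29, with 27 left out.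

**Further compounds**
F1 | step 14 | (5R,7E)-9-ethoxy-7,8-dimethyl-5-(prop-1-en-2-yl)deca-1,7,9-trien-3-ol (C3 epimers) | CCOC(=C)/C(C)=C(\C)C[C@H](CC(O)C=C)C(C)=C
F2 | step 14 | (5R,7E)-9-ethoxy-7,8-dimethyl-5-(prop-1-en-2-yl)deca-1,7,9-trien-3-one | CCOC(=C)/C(C)=C(\C)C[C@H](CC(=O)C=C)C(C)=C
F3 | step 14 | 3-ethoxy-10βH-eremophila-3,11-dien-9-one (cis-fused epimer of 21) | C=C(C)[C@@H]1C[C@]2(C)C(C)=C(OCC)CC[C@@H]2C(=O)C1
F4 | step 25 | 3α-angeloyloxy-8α-(tert-butyldimethylsilyloxy)-9β-[(E)-3-methylpent-2-enoyloxy]-4αH,10αH-eremophil-11-ene | C=C(C)[C@@H]1C[C@]2(C)[C@@H](C)[C@H](OC(=O)/C(C)=C\C)CC[C@H]2[C@@H](OC(=O)/C=C(\C)CC)[C@@H]1O[Si](C)(C)C(C)(C)C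
F5 | step 25 | 3α-angeloyloxy-9β-[(E)-3-methylpent-2-enoyloxy]-4αH,10αH-eremophil-11-en-8α-ol | C=C(C)[C@@H]1C[C@]2(C)[C@@H](C)[C@H](OC(=O)/C(C)=C\C)CC[C@H]2[C@@H](OC(=O)/C=C(\C)CC)[C@@H]1O
F6 | step 25 | 3α-angeloyloxy-9β-[(E)-3-methylpent-2-enoyloxy]-4αH,10αH-eremophil-11-en-8-one (C9 epimer of 34) | C=C(C)[C@@H]1C[C@]2(C)[C@@H](C)[C@H](OC(=O)/C(C)=C\C)CC[C@H]2[C@@H](OC(=O)/C=C(\C)CC)C1=O
F7 | step 20 | 8α-(tert-butyldimethylsilyloxy)-4αH,10αH-eremophil-11-ene-3β,9β-diol | C=C(C)[C@@H]1C[C@]2(C)[C@@H](C)[C@@H](O)CC[C@H]2[C@@H](O)[C@@H]1O[Si](C)(C)C(C)(C)C
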